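**Retrosynthetic overview**
- The target is traced back to its non-formylated depside by removing the two formyl groups of ring A (late double ortho-formylation; C3 and C5 of ring A are the only free aromatic positions in the molecule).
- The depside is cut at the aryl ester C–O bond into the ring B phenol (methyl 4-hydroxy-2-methoxy-3,5,6-trimethylbenzoate) and unprotected orsellinic acid. This is the key step, a decarboxylative aryloxy transfer from the imidazole-1-carboxylate of the phenol.
- The ring B phenol comes from methyl 2,4-dihydroxy-3,6-dimethylbenzoate by O4-benzylation/O2-methylation, C5 formylation, and one hydrogenolysis that removes the benzyl group and reduces CHO to CH3.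
- No ring is formed: both benzene rings are bought intact. The order is ring B decoration, then the ester C–O bond, then ring A formylation.

Assumption: the target has no stereocentre or other stereogenic element, so it is one achiral compound and no stereocontrol is needed.

**Step 1**
Reactants: 1 methyl 2,4-dihydroxy-3,6-dimethylbenzoate
Product: 3 methyl 4-(benzyloxy)-2-methoxy-3,6-dimethylbenzoate, via mono-benzyl ether 2 (not isolated)
Conditions: K2CO3 (3 equiv), BnBr (1.0 equiv), DMF, 25 °C; then MeI (3 equiv), 50 °C, one pot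
Reagents that add atoms: benzyl bromide, BrCc1ccccc1; iodomethane, CI
Why: Williamson ether synthesis twice in one pot: the non-chelated, more acidic 4-OH is benzylated first by one equivalent of BnBr, and the ester-chelated 2-OH, the only hydroxyl left, is then methylated by excess MeI at 50 °C.

**Step 2**
Reactants: 3 methyl 4-(benzyloxy)-2-methoxy-3,6-dimethylbenzoate
Product: 5 methyl 4-(benzyloxy)-5-formyl-2-methoxy-3,6-dimethylbenzoate, via α-chloro ether 4 (not isolated)
Conditions: Cl2CHOMe (1.5 equiv), SnCl4 (2 equiv), CH2Cl2, −20 → 0 °C; then ice, 1 M HCl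
Reagents that add atoms: dichloromethyl methyl ether, COC(Cl)Cl; water, O
Why: Rieche formylation (electrophilic aromatic substitution): C5 is the only unsubstituted position of the ring and is activated ortho to OBn and para to OMe, SnCl4 at low temperature is mild enough to leave the benzyl ether in place, and the α-chloro ether is hydrolysed to the aldehyde on work-up.

**Step 3**
Reactants: 5 methyl 4-(benzyloxy)-5-formyl-2-methoxy-3,6-dimethylbenzoate
Product: 8 methyl 4-hydroxy-2-methoxy-3,5,6-trimethylbenzoate, via hydroxy aldehyde 6 (not isolated), via benzylic alcohol 7 (not isolated)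
Conditions: H2 (4 atm), 10% Pd/C, AcOH, cat. HCl, 45 °C
Reagents that add atoms: none
Why: Catalytic hydrogenolysis: the O-benzyl group is cleaved first, the electron-rich ortho-hydroxy aldehyde is then hydrogenated to the benzylic alcohol, and its C–O bond is cleaved under the acidic conditions (benzylic cation or ortho-quinone methide on the palladium surface), while the methyl ester, the aryl methyl ether and the arene are untouched.

**Step 4**
Reactants: 8 methyl 4-hydroxy-2-methoxy-3,5,6-trimethylbenzoate; 9 orsellinic acid (2,4-dihydroxy-6-methylbenzoic acid)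
Product: 12 methyl 4-[(2,4-dihydroxy-6-methylbenzoyl)oxy]-2-methoxy-3,5,6-trimethylbenzoate, via aryl imidazole-1-carboxylate 10 (not isolated), via mixed carbonic anhydride 11 (not isolated)
Conditions: CDI (1.0 equiv), MeCN, 40 °C, 2 h; then 9 (1.1 equiv) in THF added over 2 h, 60 °C, 12 h, N2 sweep
Reagents that add atoms: 1,1'-carbonyldiimidazole (CDI), O=C(n1ccnc1)n1ccnc1
Why: Proposed new method: decarboxylative aryloxy transfer from an aryl 1H-imidazole-1-carboxylate to a free carboxylic acid, in which only the CO2H of 9 (pKa about 4) is acidic enough to protonate the imidazole of 10 and add as carboxylate to its carbonyl to give mixed carboxylic–carbonic anhydride 11, which is opened at the aroyl carbon by the released imidazole (or, through the ortho-hydroxyl, by way of an oxoketene that is insensitive to steric bulk) with irreversible loss of CO2, so that the hindered aryloxide of 8 is set free as an ion pair right beside the activated orsellinoyl unit and should capture it before a neutral phenol of a second molecule of 9 does, while no free activating agent ever meets the phenols of 9; the closest known reaction type is the esterification of carboxylic acids with alkyl imidazole-1-carboxylates (and aryl ester formation from diaryl carbonates), not yet shown for a hindered aryloxy group or an unprotected dihydroxybenzoic acid.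

**Step 5**
Reactants: 12 methyl 4-[(2,4-dihydroxy-6-methylbenzoyl)oxy]-2-methoxy-3,5,6-trimethylbenzoate
Product: 14 methyl 4-[(3,5-diformyl-2,4-dihydroxy-6-methylbenzoyl)oxy]-2-methoxy-3,5,6-trimethylbenzoate, via bis(α-chloro ether) 13 (not isolated)
Conditions: Cl2CHOMe (6 equiv), TiCl4 (8 equiv), CH2Cl2, 0 → 25 °C; then ice, 1 M HCl
Reagents that add atoms: dichloromethyl methyl ether, COC(Cl)Cl; water, O
Why: Double Rieche formylation: the titanium phenoxides of the two hydroxyls direct the electrophile to their ortho positions C3 and C5 of ring A, which are the only unsubstituted aromatic carbons in 12 (ring B is fully substituted), and the anhydrous Lewis-acid medium offers no nucleophile to cleave the doubly ortho-shielded aryl ester.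

**Compound list**
1 | methyl 2,4-dihydroxy-3,6-dimethylbenzoate | COC(=O)c1c(C)cc(O)c(C)c1O | starting material
2 | mono-benzyl ether: methyl 4-(benzyloxy)-2-hydroxy-3,6-dimethylbenzoate (not isolated) | COC(=O)c1c(C)cc(OCc2ccccc2)c(C)c1O | intermediate
3 | methyl 4-(benzyloxy)-2-methoxy-3,6-dimethylbenzoate | COC(=O)c1c(C)cc(OCc2ccccc2)c(C)c1OC | intermediate
4 | α-chloro ether: methyl 4-(benzyloxy)-5-[chloro(methoxy)methyl]-2-methoxy-3,6-dimethylbenzoate (racemic, not isolated) | COC(=O)c1c(C)c(C(Cl)OC)c(OCc2ccccc2)c(C)c1OC | intermediate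
5 | methyl 4-(benzyloxy)-5-formyl-2-methoxy-3,6-dimethylbenzoate | COC(=O)c1c(C)c(C=O)c(OCc2ccccc2)c(C)c1OC | intermediate
6 | hydroxy aldehyde: methyl 5-formyl-4-hydroxy-2-methoxy-3,6-dimethylbenzoate (not isolated) | COC(=O)c1c(C)c(C=O)c(O)c(C)c1OC | intermediate
7 | benzylic alcohol: methyl 4-hydroxy-5-(hydroxymethyl)-2-methoxy-3,6-dimethylbenzoate (not isolated) | COC(=O)c1c(C)c(CO)c(O)c(C)c1OC | intermediate
8 | methyl 4-hydroxy-2-methoxy-3,5,6-trimethylbenzoate (ring B phenol) | COC(=O)c1c(C)c(C)c(O)c(C)c1OC | intermediate
9 | orsellinic acid (2,4-dihydroxy-6-methylbenzoic acid) | Cc1cc(O)cc(O)c1C(=O)O | starting material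
10 | aryl imidazole-1-carboxylate: methyl 4-[(1H-imidazol-1-ylcarbonyl)oxy]-2-methoxy-3,5,6-trimethylbenzoate (not isolated) | COC(=O)c1c(C)c(C)c(OC(=O)n2ccnc2)c(C)c1OC | intermediate
11 | mixed carbonic anhydride: 2,4-dihydroxy-6-methylbenzoic [3-methoxy-4-(methoxycarbonyl)-2,5,6-trimethylphenyl carbonic] anhydride (not isolated) | COC(=O)c1c(C)c(C)c(OC(=O)OC(=O)c2c(C)cc(O)cc2O)c(C)c1OC | intermediate
12 | methyl 4-[(2,4-dihydroxy-6-methylbenzoyl)oxy]-2-methoxy-3,5,6-trimethylbenzoate | COC(=O)c1c(C)c(C)c(OC(=O)c2c(C)cc(O)cc2O)c(C)c1OC | intermediate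
13 | bis(α-chloro ether): methyl 4-({3,5-bis[chloro(methoxy)methyl]-2,4-dihydroxy-6-methylbenzoyl}oxy)-2-methoxy-3,5,6-trimethylbenzoate (diastereomer mixture, not isolated) | COC(=O)c1c(C)c(C)c(OC(=O)c2c(C)c(C(Cl)OC)c(O)c(C(Cl)OC)c2O)c(C)c1OC | intermediate
14 | methyl 4-[(3,5-diformyl-2,4-dihydroxy-6-methylbenzoyl)oxy]-2-methoxy-3,5,6-trimethylbenzoate (CNP0217876.0, achiral) | COC(=O)c1c(C)c(C)c(OC(=O)c2c(C)c(C=O)c(O)c(C=O)c2O)c(C)c1OC | target

**Totals**
Total step count: 5. Longest linear sequence: 5 steps (1 → 3 → 5 → 8 → 12 → 14; 9 is bought and enters at step 4).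

**Three steps most likely to fail**

Step 4 (the proposed new ester C–O bond formation). The collapse of 11 may be slow at two doubly ortho-substituted centres, and the 4-OH of a second molecule of 9 may compete and give oligo-orsellinates. The fallback uses known chemistry, sets out from 9 and 8 and comes back at 12. Acid 9 is perbenzylated (BnBr, K2CO3, DMF) to benzyl 2,4-bis(benzyloxy)-6-methylbenzoate F1. The benzyl ester is saponified (KOH, aqueous DMSO, 80 °C) to 2,4-bis(benzyloxy)-6-methylbenzoic acid F2. F2 is condensed with 8 through its mixed trifluoroacetic anhydride ((CF3CO)2O, toluene, 25 °C) to methyl 4-{[2,4-bis(benzyloxy)-6-methylbenzoyl]oxy}-2-methoxy-3,5,6-trimethylbenzoate F3. Hydrogenolysis (H2, 10% Pd/C, EtOAc) then gives 12.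

Step 5 (double formylation of the depside). It may stop at the mono-aldehyde, and TiCl4 may demethylate the ester-chelated methoxy group of ring B. The fallback puts the formyl groups in before the ester bond; it sets out from 9 and 8 and comes back at 14. Acid 9 is esterified at the carboxylate only (allyl bromide, KHCO3, DMF) to prop-2-en-1-yl 2,4-dihydroxy-6-methylbenzoate F4. F4 is diformylated under Duff conditions (hexamethylenetetramine, CF3CO2H, 70 °C, then aqueous HCl) to prop-2-en-1-yl 3,5-diformyl-2,4-dihydroxy-6-methylbenzoate F5. The allyl group is removed (cat. Pd(PPh3)4, TolSO2Na, THF–MeOH, 25 °C) to give 3,5-diformyl-2,4-dihydroxy-6-methylbenzoic acid F6. Both hydroxyls of F6 are chelated by flanking carbonyls, so it is coupled without protection to 8 with a carbodiimide (DCC, toluene–ether, 25 °C) to give 14.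

Step 3 (one-pot debenzylation and CHO → CH3). The hindered, electron-rich carbonyl may stall at 6 or 7; the benzyl ether may also be partly lost already in step 2. The fallback brings in the methyl group by cross-coupling; it sets out from 3 and comes back at 8. Compound 3 is brominated at its only free ring position (NBS, MeCN, 25 °C) to methyl 4-(benzyloxy)-5-bromo-2-methoxy-3,6-dimethylbenzoate F7. Suzuki–Miyaura methylation (trimethylboroxine, Pd(OAc)2/SPhos, K3PO4, toluene–H2O, 100 °C) gives methyl 4-(benzyloxy)-2-methoxy-3,5,6-trimethylbenzoate F8. Simple O-debenzylation (H2, 10% Pd/C, EtOAc) then gives 8.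

**Further compounds**
F1 | step 4 | benzyl 2,4-bis(benzyloxy)-6-methylbenzoate | Cc1cc(OCc2ccccc2)cc(OCc3ccccc3)c1C(=O)OCc4ccccc4
F2 | step 4 | 2,4-bis(benzyloxy)-6-methylbenzoic acid | Cc1cc(OCc2ccccc2)cc(OCc3ccccc3)c1C(=O)O
F3 | step 4 | methyl 4-{[2,4-bis(benzyloxy)-6-methylbenzoyl]oxy}-2-methoxy-3,5,6-trimethylbenzoate | COC(=O)c1c(C)c(C)c(OC(=O)c2c(C)cc(OCc3ccccc3)cc2OCc4ccccc4)c(C)c1OC
F4 | step 5 | prop-2-en-1-yl 2,4-dihydroxy-6-methylbenzoate | Cc1cc(O)cc(O)c1C(=O)OCC=C
F5 | step 5 | prop-2-en-1-yl 3,5-diformyl-2,4-dihydroxy-6-methylbenzoate | Cc1c(C=O)c(O)c(C=O)c(O)c1C(=O)OCC=C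
F6 | step 5 | 3,5-diformyl-2,4-dihydroxy-6-methylbenzoic acid | Cc1c(C=O)c(O)c(C=O)c(O)c1C(=O)O
F7 | step 3 | methyl 4-(benzyloxy)-5-bromo-2-methoxy-3,6-dimethylbenzoate | COC(=O)c1c(C)c(Br)c(OCc2ccccc2)c(C)c1OC
F8 | step 3 | methyl 4-(benzyloxy)-2-methoxy-3,5,6-trimethylbenzoate | COC(=O)c1c(C)c(C)c(OCc2ccccc2)c(C)c1OC
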